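**Plan**
1. The retrosynthesis first cuts the two C–C bonds of the CH2 bridge (ring A carbon–CH2 and CH2–ring B enol carbon). This gives a prenylated isobutyrylphloroglucinol (ring A) and the free ring B acid.
2. Ring B is then cut between its enol CH carbon and the adjacent C–OH carbon beside the quaternary centre (Claisen disconnection). Tying the freed acyl carbon to the oxygen of the remote ring carbonyl turns the carbocycle into a pyran-2,4-dione, whose C3–prenyl and C3–isobutyryl bonds are cut last.
3. Enabling feature: ring B is an enolised cyclohexane-1,3,5-trione whose quaternary carbon (prenyl, isobutyryl) lies between two ring carbonyl carbons. It is therefore an isomer of a 3,3-disubstituted 5,6-dimethylpyran-2,4-dione, in which these two flanks are a lactone C=O and a ketone instead of two enol arms differing only by H versus CH3.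
4. Forward order: pyranone ring (from 3-methylpentane-2,4-dione and CO2), C3 acylation, C3 prenylation, pyranone-to-carbocycle ring change (ring B), then union with ring A (made separately from phloroglucinol) through a Mannich base.
5. Stereochemistry: the single stereocentre is set in step 5 by ligand-controlled Tsuji–Trost prenylation of the planar pyronate. It has no α-hydrogen and is carried unchanged into ring B and the target.

Key step: step 6

Assumption on configuration: the (1R,2R)-diphosphine is taken to deliver the (3S)-pyrandione 9; should the sense of induction be opposite, the (1S,2S)-ligand is used with no other change.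
Assumption on tautomers: ring B compounds are drawn in the enol form of the target; the descriptor of the quaternary carbon changes from R in 11 to S in 18 only because the CIP ranking of its neighbours changes when the bridge is attached.

**Step 1**
Reactants: 1 3-methylpentane-2,4-dione
Product: 2 4-methyl-3,5-dioxohexanoic acid
Conditions: LiN(i-Pr)2 (2.2 equiv), THF, 0 °C; cannulate onto excess CO2, Et2O, −78 °C; cold 1 M HCl; use crude at once
Reagents that add atoms: carbon dioxide, O=C=O
Why: The 1,3-diketone dianion reacts with electrophiles at its more basic terminal carbon, so carboxylation of the dianion should give the β,δ-diketo acid.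

**Step 2**
Reactants: 2 4-methyl-3,5-dioxohexanoic acid
Product: 3 4-hydroxy-5,6-dimethyl-2H-pyran-2-one
Conditions: 1,1'-carbonyldiimidazole (1.2 equiv), THF, rt; 1 M HCl
Reagents that add atoms: none
Why: Activation of the acid as its acyl imidazolide lets the enol oxygen of the δ-ketone close the six-membered enol lactone, the usual lactonisation of β,δ-diketo acids to 4-hydroxy-2-pyrones.

**Step 3**
Reactants: 3 4-hydroxy-5,6-dimethyl-2H-pyran-2-one; 4 2-methylpropanoyl chloride (isobutyryl chloride)
Product: 6 4-hydroxy-5,6-dimethyl-3-(2-methylpropanoyl)-2H-pyran-2-one, via enol isobutyrate 5 (not isolated)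
Conditions: 4 (1.1 equiv), Et3N, CH2Cl2, 0 °C; then DMAP (0.2 equiv), toluene, 80 °C
Reagents that add atoms: none
Why: O-Acylation of the 4-hydroxyl followed by DMAP-mediated 1,3-acyl shift (Fries-type O-to-C migration through an acylpyridinium pyronate ion pair) should place the isobutyryl group at C3, the only free nucleophilic ring carbon.

**Step 4**
Reactants: 7 3-methylbut-2-en-1-ol
Product: 8 tert-butyl 3-methylbut-2-en-1-yl carbonate
Conditions: Boc2O (1.2 equiv), DMAP (0.1 equiv), CH2Cl2, 0 °C → rt
Reagents that add atoms: di-tert-butyl dicarbonate, CC(C)(C)OC(=O)OC(=O)OC(C)(C)C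
Why: DMAP-catalysed acyl transfer to the primary allylic alcohol gives the mixed carbonate, chosen over the methyl carbonate so that the later ionisation releases non-nucleophilic tert-butanol and not methanol.

**Step 5**
Reactants: 6 4-hydroxy-5,6-dimethyl-3-(2-methylpropanoyl)-2H-pyran-2-one; 8 tert-butyl 3-methylbut-2-en-1-yl carbonate
Product: 9 (3S)-5,6-dimethyl-3-(3-methylbut-2-en-1-yl)-3-(2-methylpropanoyl)-2H-pyran-2,4(3H)-dione
Conditions: 8 (1.2 equiv), Pd2(dba)3·CHCl3 (2.5 mol %), (1R,2R)-N,N'-bis[2-(diphenylphosphanyl)benzoyl]cyclohexane-1,2-diamine (7.5 mol %), degassed CH2Cl2, 0 °C → rt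
Reagents that add atoms: none
Why: In this Tsuji–Trost asymmetric allylic alkylation zerovalent palladium ionises 8 to a ligand-bound cationic (η3-prenyl)palladium complex and tert-butoxide, which deprotonates the acidic enol 6; the soft tricarbonyl-stabilised anion should attack the unsubstituted allyl terminus through C3 (O-prenyl isomers can re-ionise and funnel to the C-prenyl product), and the chiral pocket of the diphosphine distinguishes the two faces of the planar anion, whose lactone and ketone flanks differ strongly, to set the quaternary (S) centre.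

**Step 6**
Reactants: 9 (3S)-5,6-dimethyl-3-(3-methylbut-2-en-1-yl)-3-(2-methylpropanoyl)-2H-pyran-2,4(3H)-dione
Product: 11 (4R)-3,5-dihydroxy-2-methyl-4-(3-methylbut-2-en-1-yl)-4-(2-methylpropanoyl)cyclohexa-2,5-dien-1-one (ring B acid), via triketo methyl ester 10 (not isolated)
Conditions: Mg(OMe)2 (1.1 equiv), MeOH–THF, −20 → 0 °C; evaporate, strip with toluene; LiN(SiMe3)2 (3.5 equiv), THF, −78 → −20 °C; cold 1 M HCl
Reagents that add atoms: none
Why: Methoxide delivered by Mg(OMe)2 attacks the lactone carbonyl C2, which as an enol ester is the most electrophilic and least shielded of the three carbonyls on the quaternary carbon, and the ring opens to triketo ester 10, held as the magnesium chelate of its 2-methyl-1,3-diketone. LiN(SiMe3)2 then removes a proton from the terminal methyl group (the former 6-methyl) of this chelated diketonate, and the carbanion attacks the methyl ester in a 6-(enolendo)-exo-trig closure, expels the methoxide taken up before and leaves ring B as its doubly stabilised enolate, which makes the sequence irreversible. The closest known reaction type is the intramolecular Claisen (Dieckmann-type) condensation of β,δ-diketo ester dianions to cyclohexane-1,3,5-triones, the bond construction by which triketo esters and 4-hydroxy-2-pyrones are converted into phloroglucinols. No stereocentre is created, because the methyl-bearing carbon ends as an enol carbon, and the quaternary carbon has no α-hydrogen, so the configuration from step 5 is carried over unchanged. The step needs acylation at the ester to outrun retro-Claisen loss of the isobutyryl group and aldol addition to the isobutyryl ketone: the diketone is kept as a chelated enolate so that the quaternary carbon is a poor leaving group, the amide base is non-nucleophilic and used cold, the isopropyl ketone is shielded on both sides, and an aldolate can revert whereas the Claisen product cannot.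

**Step 7**
Reactants: 12 phloroglucinol; 4 2-methylpropanoyl chloride (isobutyryl chloride)
Product: 13 2-methyl-1-(2,4,6-trihydroxyphenyl)propan-1-one
Conditions: AlCl3 (4 equiv), CH2Cl2–MeNO2, 0 → 40 °C; aq. HCl
Reagents that add atoms: none
Why: Friedel–Crafts acylation of the symmetrical triphenol gives a single regioisomer and stops after one acyl group because the ketone deactivates the ring.

**Step 8**
Reactants: 13 2-methyl-1-(2,4,6-trihydroxyphenyl)propan-1-one; 14 1-bromo-3-methylbut-2-ene
Product: 15 2-methyl-1-[2,4,6-trihydroxy-3-(3-methylbut-2-en-1-yl)phenyl]propan-1-one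
Conditions: 14 (0.9 equiv), 10 % aq. KOH, 0 °C; chromatographic removal of diprenylated material
Reagents that add atoms: none
Why: The phloroglucinol phenolate is C-alkylated in water, where hydrogen bonding suppresses O-alkylation; the two free ring carbons are equivalent, and a deficit of bromide limits double prenylation.

**Step 9**
Reactants: 15 2-methyl-1-[2,4,6-trihydroxy-3-(3-methylbut-2-en-1-yl)phenyl]propan-1-one
Product: 16 1-[3-[(dimethylamino)methyl]-2,4,6-trihydroxy-5-(3-methylbut-2-en-1-yl)phenyl]-2-methylpropan-1-one
Conditions: Me2N=CH2+ I− (1.1 equiv), Et3N (1.1 equiv), CH2Cl2, 0 °C → rt; used crude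
Reagents that add atoms: N,N-dimethylmethyleneiminium iodide, C=[N+](C)C.[I-]
Why: In this Mannich reaction the preformed iminium ion attacks the only free, strongly activated ring carbon, and its use in excess under anhydrous conditions should hold back the methylene-bis by-product.

**Step 10**
Reactants: 16 1-[3-[(dimethylamino)methyl]-2,4,6-trihydroxy-5-(3-methylbut-2-en-1-yl)phenyl]-2-methylpropan-1-one; 11 (4R)-3,5-dihydroxy-2-methyl-4-(3-methylbut-2-en-1-yl)-4-(2-methylpropanoyl)cyclohexa-2,5-dien-1-one
Product: 18 1-[3-{[(3S)-2,4-dihydroxy-5-methyl-3-(3-methylbut-2-en-1-yl)-3-(2-methylpropanoyl)-6-oxocyclohexa-1,4-dien-1-yl]methyl}-2,4,6-trihydroxy-5-(3-methylbut-2-en-1-yl)phenyl]-2-methylpropan-1-one (target CNP0191741.1), via ortho-quinone methide 17 (not isolated)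
Conditions: 11 (1.0 equiv), 16 (1.1 equiv), 1,4-dioxane, 60 °C, N2 stream
Reagents that add atoms: none
Why: Proton transfer from the acidic enol 11 to the Mannich base assists loss of dimethylamine to the ortho-quinone methide 17, and the only free enol carbon of 11 adds to it in a Michael reaction that restores the aromaticity of ring A; the quaternary stereocentre is not involved.

**Compound list**
1 | 3-methylpentane-2,4-dione | CC(=O)C(C)C(C)=O | starting material
2 | 4-methyl-3,5-dioxohexanoic acid | CC(=O)C(C)C(=O)CC(=O)O | intermediate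
3 | 4-hydroxy-5,6-dimethyl-2H-pyran-2-one | CC1=C(C)C(O)=CC(=O)O1 | intermediate
4 | 2-methylpropanoyl chloride (isobutyryl chloride) | CC(C)C(=O)Cl | starting material
5 | 5,6-dimethyl-2-oxo-2H-pyran-4-yl 2-methylpropanoate (not isolated) | CC1=C(C)C(OC(=O)C(C)C)=CC(=O)O1 | intermediate
6 | 4-hydroxy-5,6-dimethyl-3-(2-methylpropanoyl)-2H-pyran-2-one | CC1=C(C)C(O)=C(C(=O)C(C)C)C(=O)O1 | intermediate
7 | 3-methylbut-2-en-1-ol | CC(C)=CCO | starting material
8 | tert-butyl 3-methylbut-2-en-1-yl carbonate | CC(C)=CCOC(=O)OC(C)(C)C | intermediate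
9 | (3S)-5,6-dimethyl-3-(3-methylbut-2-en-1-yl)-3-(2-methylpropanoyl)-2H-pyran-2,4(3H)-dione | O=C1[C@@](CC=C(C)C)(C(=O)C(C)C)C(=O)C(C)=C(C)O1 | intermediate
10 | methyl (2S)-4-methyl-2-(3-methylbut-2-en-1-yl)-2-(2-methylpropanoyl)-3,5-dioxohexanoate (not isolated; present as its magnesium enolate) | COC(=O)[C@@](CC=C(C)C)(C(=O)C(C)C)C(=O)C(C)C(C)=O | intermediate
11 | (4R)-3,5-dihydroxy-2-methyl-4-(3-methylbut-2-en-1-yl)-4-(2-methylpropanoyl)cyclohexa-2,5-dien-1-one (ring B acid) | O=C1C=C(O)[C@@](CC=C(C)C)(C(=O)C(C)C)C(O)=C1C | intermediate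
12 | phloroglucinol (benzene-1,3,5-triol) | Oc1cc(O)cc(O)c1 | starting material
13 | 2-methyl-1-(2,4,6-trihydroxyphenyl)propan-1-one | CC(C)C(=O)c1c(O)cc(O)cc1O | intermediate
14 | 1-bromo-3-methylbut-2-ene | CC(C)=CCBr | starting material
15 | 2-methyl-1-[2,4,6-trihydroxy-3-(3-methylbut-2-en-1-yl)phenyl]propan-1-one | CC(C)=CCc1c(O)cc(O)c(C(=O)C(C)C)c1O | intermediate
16 | 1-[3-[(dimethylamino)methyl]-2,4,6-trihydroxy-5-(3-methylbut-2-en-1-yl)phenyl]-2-methylpropan-1-one | CC(C)=CCc1c(O)c(CN(C)C)c(O)c(C(=O)C(C)C)c1O | intermediate
17 | 3,5-dihydroxy-6-methylidene-2-(3-methylbut-2-en-1-yl)-4-(2-methylpropanoyl)cyclohexa-2,4-dien-1-one (not isolated) | CC(C)=CCC1=C(O)C(C(=O)C(C)C)=C(O)C(=C)C1=O | intermediate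
18 | 1-[3-{[(3S)-2,4-dihydroxy-5-methyl-3-(3-methylbut-2-en-1-yl)-3-(2-methylpropanoyl)-6-oxocyclohexa-1,4-dien-1-yl]methyl}-2,4,6-trihydroxy-5-(3-methylbut-2-en-1-yl)phenyl]-2-methylpropan-1-one | CC(C)=CCc1c(O)c(CC2=C(O)[C@@](CC=C(C)C)(C(=O)C(C)C)C(O)=C(C)C2=O)c(O)c(C(=O)C(C)C)c1O | target

**Count**
Total steps: 10. Longest linear sequence: 6 steps (steps 1, 2, 3, 5, 6 and 10); the ring A branch (steps 7 to 9) and the carbonate (step 4) are convergent.

**Steps most likely to fail**

Step 6. The ring change may be defeated by retro-Claisen loss of the isobutyryl group from the triacyl carbon during methanolysis, or by slow acylation from the weakly acidic terminal methyl group. The fallback activates the nucleophilic carbon with an ester so that the same bond forms under Mg(OMe)2 alone. It sets out from 3 and comes back at 11.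
- The dianion of 3 (LiN(i-Pr)2, 3 equiv, THF, −78 °C) would be acylated at the 6-methyl group with Boc2O to give tert-butyl 2-(4-hydroxy-3-methyl-6-oxo-6H-pyran-2-yl)acetate F1.
- O-Acylation with 4 and DMAP-mediated acyl shift as in step 3 would give tert-butyl 2-[4-hydroxy-3-methyl-5-(2-methylpropanoyl)-6-oxo-6H-pyran-2-yl]acetate F2.
- Prenylation with 8 under the conditions of step 5 would give tert-butyl 2-[(5S)-3-methyl-5-(3-methylbut-2-en-1-yl)-5-(2-methylpropanoyl)-4,6-dioxo-5,6-dihydro-4H-pyran-2-yl]acetate F3.
- Mg(OMe)2 in MeOH at rt would open the lactone to 7-tert-butyl 1-methyl (2S)-4-methyl-2-(3-methylbut-2-en-1-yl)-2-(2-methylpropanoyl)-3,5-dioxoheptanedioate F4 (not isolated). Its methylene between ketone and tert-butyl ester is acidic enough for a magnesium-templated Claisen condensation of the polyketide type, closing ring B as tert-butyl (3S)-2,4-dihydroxy-5-methyl-3-(3-methylbut-2-en-1-yl)-3-(2-methylpropanoyl)-6-oxocyclohexa-1,4-diene-1-carboxylate F5.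
- Cleavage of the tert-butyl ester (TMSOTf, 2,6-lutidine, CH2Cl2, 0 °C, then aqueous work-up at pH 3) would give (3S)-2,4-dihydroxy-5-methyl-3-(3-methylbut-2-en-1-yl)-3-(2-methylpropanoyl)-6-oxocyclohexa-1,4-diene-1-carboxylic acid F6 (not isolated), a vinylogous β-keto acid that should lose CO2 at rt to give 11.

Step 5. Facial selectivity on the tricarbonyl-stabilised anion may be poor, and re-ionisation of the product C–allyl bond by zerovalent palladium may erode the enantiomeric purity. The fallback gives up catalytic induction. It sets out from 6 and comes back at 9.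
- Prenylation of 6 with 8 and Pd(PPh3)4 (THF, rt) would give racemic 5,6-dimethyl-3-(3-methylbut-2-en-1-yl)-3-(2-methylpropanoyl)-2H-pyran-2,4(3H)-dione F7.
- Preparative supercritical-fluid chromatography on an amylose tris(3,5-dimethylphenylcarbamate) phase would separate 9 from the (3R)-enantiomer F8, which is discarded.

Step 10. The bridge may scramble by reversible quinone methide formation to symmetrical methylene-bis products, the liberated dimethylamine may deacylate ring B, and the adduct may cyclise through a phenol oxygen. The fallback brings in the bridge carbon at the aldehyde oxidation level and fixes it by an irreversible reduction. It sets out from 15 and comes back at 18.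
- Vilsmeier–Haack formylation of 15 (POCl3, DMF, EtOAc, 0 °C → rt, aqueous hydrolysis) at the only free ring carbon would give 2,4,6-trihydroxy-3-(3-methylbut-2-en-1-yl)-5-(2-methylpropanoyl)benzaldehyde F9.
- Knoevenagel condensation of F9 with 11 (L-proline 20 mol %, CH2Cl2–EtOH, rt) would be run in the presence of diethyl 1,4-dihydro-2,6-dimethylpyridine-3,5-dicarboxylate. It would form the arylmethylidene trione F10 (not isolated), which is reduced in the flask by hydride transfer to 18; no free amine is released.

**Further compounds**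
F1 | step 6 | tert-butyl 2-(4-hydroxy-3-methyl-6-oxo-6H-pyran-2-yl)acetate | O=C1C=C(O)C(C)=C(CC(=O)OC(C)(C)C)O1
F2 | step 6 | tert-butyl 2-[4-hydroxy-3-methyl-5-(2-methylpropanoyl)-6-oxo-6H-pyran-2-yl]acetate | O=C1C(C(=O)C(C)C)=C(O)C(C)=C(CC(=O)OC(C)(C)C)O1
F3 | step 6 | tert-butyl 2-[(5S)-3-methyl-5-(3-methylbut-2-en-1-yl)-5-(2-methylpropanoyl)-4,6-dioxo-5,6-dihydro-4H-pyran-2-yl]acetate | O=C1[C@@](CC=C(C)C)(C(=O)C(C)C)C(=O)C(C)=C(CC(=O)OC(C)(C)C)O1
F4 | step 6 | 7-tert-butyl 1-methyl (2S)-4-methyl-2-(3-methylbut-2-en-1-yl)-2-(2-methylpropanoyl)-3,5-dioxoheptanedioate (not isolated) | COC(=O)[C@@](CC=C(C)C)(C(=O)C(C)C)C(=O)C(C)C(=O)CC(=O)OC(C)(C)C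
F5 | step 6 | tert-butyl (3S)-2,4-dihydroxy-5-methyl-3-(3-methylbut-2-en-1-yl)-3-(2-methylpropanoyl)-6-oxocyclohexa-1,4-diene-1-carboxylate | CC1=C(O)[C@](CC=C(C)C)(C(=O)C(C)C)C(O)=C(C(=O)OC(C)(C)C)C1=O
F6 | step 6 | (3S)-2,4-dihydroxy-5-methyl-3-(3-methylbut-2-en-1-yl)-3-(2-methylpropanoyl)-6-oxocyclohexa-1,4-diene-1-carboxylic acid (not isolated) | CC1=C(O)[C@](CC=C(C)C)(C(=O)C(C)C)C(O)=C(C(=O)O)C1=O
F7 | step 5 | racemic 5,6-dimethyl-3-(3-methylbut-2-en-1-yl)-3-(2-methylpropanoyl)-2H-pyran-2,4(3H)-dione | O=C1C(CC=C(C)C)(C(=O)C(C)C)C(=O)C(C)=C(C)O1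
F8 | step 5 | (3R)-5,6-dimethyl-3-(3-methylbut-2-en-1-yl)-3-(2-methylpropanoyl)-2H-pyran-2,4(3H)-dione | O=C1[C@](CC=C(C)C)(C(=O)C(C)C)C(=O)C(C)=C(C)O1
F9 | step 10 | 2,4,6-trihydroxy-3-(3-methylbut-2-en-1-yl)-5-(2-methylpropanoyl)benzaldehyde | CC(C)=CCc1c(O)c(C=O)c(O)c(C(=O)C(C)C)c1O
F10 | step 10 | arylmethylidene trione from F9 and 11, quaternary carbon configured as in 11 (not isolated) | CC(C)=CCc1c(O)c(C=C2C(=O)C(C)=C(O)[C@](CC=C(C)C)(C(=O)C(C)C)C2=O)c(O)c(C(=O)C(C)C)c1O
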